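## Retrosynthetic overview

1. The last operation is a fluoride unmasking of three aryl silyl ethers and a 2-(trimethylsilyl)ethyl ester.
2. The only ring built is the 2,3,4,7-tetrahydrooxepine, closed second to last by ring-closing metathesis (C5=C6) between a but-3-enyl arm and a 2-substituted allyl ether; both benzene rings are bought intact.
3. The tertiary ether (C2–O–C7) comes from acid-catalysed trichloroacetimidate O-alkylation of a tertiary aldol carbinol with the complete side chain, which already carries the p-coumarate.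
4. The key C–C bond (C2 to the aroylmethyl CH2) is made by an enantioselective Mukaiyama aldol of the 2',5'-dihydroxyacetophenone enolsilane with 2-(trimethylsilyl)ethyl 2-oxohex-5-enoate, which sets the single (S) stereocentre.
5. The side chain comes from mono-PMB 2-methylidenepropane-1,3-diol by Johnson–Claisen rearrangement, (E)-selective Wittig olefination, reduction and Steglich esterification.

Assumption: the target stereocentre is (S) as read from the SMILES, and the si-face preference known for [Cu((S,S)-t-Bu-box)](OTf)2 with pyruvate esters is taken to hold for the homoallyl α-keto ester used here.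

## Route

Abbreviations: TBS = tert-butyldimethylsilyl; PMB = 4-methoxybenzyl; (S,S)-t-Bu-box = 2,2'-(propane-2,2-diyl)bis[(4S)-4-tert-butyl-4,5-dihydro-1,3-oxazole].

**Step 1**
Reactants: 1 1-(2,5-dihydroxyphenyl)ethan-1-one
Product: 2 1-[2,5-bis(tert-butyldimethylsilyloxy)phenyl]ethan-1-one
Conditions: TBSCl (2.5 equiv), imidazole (5 equiv), DMF, rt → 40 °C
Reagents that add atoms: tert-butyldimethylsilyl chloride (TBSCl), CC(C)(C)[Si](C)(C)Cl
Why: Imidazole-mediated silylation protects both phenols as silyl ethers that tolerate the later Lewis and Brønsted acid steps and leave with fluoride at the end.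

**Step 2**
Reactants: 2 1-[2,5-bis(tert-butyldimethylsilyloxy)phenyl]ethan-1-one
Product: 3 {1-[2,5-bis(tert-butyldimethylsilyloxy)phenyl]ethenyloxy}trimethylsilane
Conditions: TMSOTf (1.2 equiv), Et3N (1.5 equiv), CH2Cl2, 0 °C
Reagents that add atoms: trimethylsilyl trifluoromethanesulfonate (TMSOTf), C[Si](C)(C)OS(=O)(=O)C(F)(F)F
Why: Soft enolisation of the methyl ketone, the only enolisable site, gives the enolsilane needed for the Mukaiyama aldol.

**Step 3**
Reactants: 4 oxalyl chloride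
Product: 6 bis[2-(trimethylsilyl)ethyl] oxalate, via 2-(trimethylsilyl)ethyl chlorooxoacetate 5 (not isolated)
Conditions: 2-(trimethylsilyl)ethanol (2.1 equiv), pyridine (2.3 equiv), CH2Cl2, 0 °C → rt
Reagents that add atoms: 2-(trimethylsilyl)ethanol, C[Si](C)(C)CCO
Why: Double acylation of the alcohol by the diacid chloride installs an ester that fluoride removes at the end without any hydrolysis step.

**Step 4**
Reactants: 6 bis[2-(trimethylsilyl)ethyl] oxalate; 7 but-3-enylmagnesium bromide (0.5 M in THF)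
Product: 9 2-(trimethylsilyl)ethyl 2-oxohex-5-enoate, via bromomagnesium hemiketal alkoxide 8 (not isolated)
Conditions: 6 (1.2 equiv), THF, −78 °C, slow addition of 7; then 1 M HCl, −78 °C → rt
Reagents that add atoms: none
Why: Grignard mono-addition to a dialkyl oxalate stops at the tetrahedral magnesium alkoxide, which is stable at −78 °C and collapses to the α-keto ester only on acidic quench.

**Step 5**
Reactants: 3 {1-[2,5-bis(tert-butyldimethylsilyloxy)phenyl]ethenyloxy}trimethylsilane; 9 2-(trimethylsilyl)ethyl 2-oxohex-5-enoate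
Product: 11 2-(trimethylsilyl)ethyl (2S)-2-{2-[2,5-bis(tert-butyldimethylsilyloxy)phenyl]-2-oxoethyl}-2-hydroxyhex-5-enoate, via tertiary trimethylsilyl ether 10 (not isolated)
Conditions: [Cu((S,S)-t-Bu-box)](OTf)2 (10 mol%), 3 (1.3 equiv), THF, −78 → −40 °C; then 1 M HCl, THF, rt
Reagents that add atoms: none
Why: In this catalytic enantioselective Mukaiyama aldol the α-keto ester chelates the square-planar divalent copper centre through both carbonyls, a tert-butyl group of the ligand blocks the re face, and the enolsilane adds to the si face of the ketone to give the (2S) tertiary carbinol, freed from its trimethylsilyl ether by dilute acid.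

**Step 6**
Reactants: 12 2-methylidenepropane-1,3-diol
Product: 14 2-{[(4-methoxyphenyl)methoxy]methyl}prop-2-en-1-ol, via sodium monoalkoxide 13 (not isolated)
Conditions: 12 (1.5 equiv), NaH (1.0 equiv), THF/DMF 4:1, 0 °C; PMBCl (1.0 equiv), Bu4NI (5 mol%), 0 °C → rt
Reagents that add atoms: 4-methoxybenzyl chloride (PMBCl), COc1ccc(CCl)cc1
Why: Williamson etherification of the symmetric diol, with the diol in excess, gives mainly the mono-ether and differentiates the two allylic hydroxyls.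

**Step 7**
Reactants: 14 2-{[(4-methoxyphenyl)methoxy]methyl}prop-2-en-1-ol; 15 triethyl orthoacetate
Product: 18 ethyl 4-{[(4-methoxyphenyl)methoxy]methyl}pent-4-enoate, via mixed orthoester 16 (not isolated), via ketene acetal 17 (not isolated)
Conditions: 15 (6 equiv), EtCO2H (10 mol%), 140 °C, EtOH distilled off
Reagents that add atoms: none
Why: The Johnson–Claisen rearrangement ([3,3]-sigmatropic shift of the ketene acetal) delivers the 1,1-disubstituted alkene and the two-carbon ester extension in one operation.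

**Step 8**
Reactants: 18 ethyl 4-{[(4-methoxyphenyl)methoxy]methyl}pent-4-enoate
Product: 20 4-{[(4-methoxyphenyl)methoxy]methyl}pent-4-enal, via diisobutylaluminium hemiacetal 19 (not isolated)
Conditions: i-Bu2AlH (1.05 equiv), CH2Cl2, −78 °C; MeOH, then aq. KNaC4H4O6
Reagents that add atoms: none
Why: Partial hydride reduction of the ester stops at the aldehyde because the tetrahedral aluminium hemiacetal survives at −78 °C until work-up.

**Step 9**
Reactants: 20 4-{[(4-methoxyphenyl)methoxy]methyl}pent-4-enal; 21 ethyl 2-(triphenyl-λ5-phosphanylidene)propanoate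
Product: 22 ethyl (2E)-6-{[(4-methoxyphenyl)methoxy]methyl}-2-methylhepta-2,6-dienoate
Conditions: 21 (1.3 equiv), CH2Cl2, rt, 16 h
Reagents that add atoms: none
Why: Wittig olefination with a stabilised α-methyl ylide gives the (E)-trisubstituted enoate (E/Z above 20:1) under thermodynamic control of oxaphosphetane formation.

**Step 10**
Reactants: 22 ethyl (2E)-6-{[(4-methoxyphenyl)methoxy]methyl}-2-methylhepta-2,6-dienoate
Product: 24 (2E)-6-{[(4-methoxyphenyl)methoxy]methyl}-2-methylhepta-2,6-dien-1-ol, via diisobutylaluminium allyl alkoxide 23 (not isolated)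
Conditions: i-Bu2AlH (2.3 equiv), CH2Cl2, −78 → −20 °C; aq. KNaC4H4O6
Reagents that add atoms: none
Why: 1,2-Hydride reduction of the enoate gives the (E)-allylic alcohol with the olefin geometry untouched.

**Step 11**
Reactants: 25 (2E)-3-(4-hydroxyphenyl)prop-2-enoic acid
Product: 27 (2E)-3-[4-(tert-butyldimethylsilyloxy)phenyl]prop-2-enoic acid, via bis-silylated coumarate 26 (not isolated)
Conditions: TBSCl (2.4 equiv), imidazole (5 equiv), DMF, rt; then AcOH/THF/H2O 3:1:1, rt
Reagents that add atoms: tert-butyldimethylsilyl chloride (TBSCl), CC(C)(C)[Si](C)(C)Cl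
Why: Exhaustive silylation followed by selective hydrolysis of the far more labile silyl ester leaves the phenol protected and the acid free.

**Step 12**
Reactants: 24 (2E)-6-{[(4-methoxyphenyl)methoxy]methyl}-2-methylhepta-2,6-dien-1-ol; 27 (2E)-3-[4-(tert-butyldimethylsilyloxy)phenyl]prop-2-enoic acid
Product: 28 (2E)-6-{[(4-methoxyphenyl)methoxy]methyl}-2-methylhepta-2,6-dien-1-yl (2E)-3-[4-(tert-butyldimethylsilyloxy)phenyl]prop-2-enoate
Conditions: DCC (1.2 equiv), DMAP (10 mol%), CH2Cl2, 0 °C → rt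
Reagents that add atoms: none
Why: Steglich esterification of the unhindered primary allylic alcohol installs the coumarate early, so no protecting group is needed on this oxygen and the ester is inert to the acid, metathesis and fluoride steps that follow.

**Step 13**
Reactants: 28 (2E)-6-{[(4-methoxyphenyl)methoxy]methyl}-2-methylhepta-2,6-dien-1-yl (2E)-3-[4-(tert-butyldimethylsilyloxy)phenyl]prop-2-enoate
Product: 29 (2E)-6-(hydroxymethyl)-2-methylhepta-2,6-dien-1-yl (2E)-3-[4-(tert-butyldimethylsilyloxy)phenyl]prop-2-enoate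
Conditions: DDQ (1.3 equiv), CH2Cl2/pH 7 phosphate buffer 10:1, 0 °C
Reagents that add atoms: none
Why: Oxidative cleavage of the PMB ether by DDQ (hydride abstraction, then hydrolysis of the oxocarbenium ion) is neutral and leaves the silyl ether, the ester and the alkenes intact.

**Step 14**
Reactants: 29 (2E)-6-(hydroxymethyl)-2-methylhepta-2,6-dien-1-yl (2E)-3-[4-(tert-butyldimethylsilyloxy)phenyl]prop-2-enoate
Product: 30 (2E)-2-methyl-6-{[(2,2,2-trichloroethanimidoyl)oxy]methyl}hepta-2,6-dien-1-yl (2E)-3-[4-(tert-butyldimethylsilyloxy)phenyl]prop-2-enoate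
Conditions: Cl3CCN (3 equiv), DBU (10 mol%), CH2Cl2, 0 °C, 1 h; used at once
Reagents that add atoms: trichloroacetonitrile, ClC(Cl)(Cl)C#N
Why: Base-catalysed addition of the alcohol to trichloroacetonitrile gives the allylic trichloroacetimidate, an alkylating agent that works under acid catalysis.

**Step 15**
Reactants: 11 2-(trimethylsilyl)ethyl (2S)-2-{2-[2,5-bis(tert-butyldimethylsilyloxy)phenyl]-2-oxoethyl}-2-hydroxyhex-5-enoate; 30 (2E)-2-methyl-6-{[(2,2,2-trichloroethanimidoyl)oxy]methyl}hepta-2,6-dien-1-yl (2E)-3-[4-(tert-butyldimethylsilyloxy)phenyl]prop-2-enoate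
Product: 31 2-(trimethylsilyl)ethyl (2S)-2-{2-[2,5-bis(tert-butyldimethylsilyloxy)phenyl]-2-oxoethyl}-2-{[(5E)-7-({(2E)-3-[4-(tert-butyldimethylsilyloxy)phenyl]prop-2-enoyl}oxy)-6-methyl-2-methylidenehept-5-en-1-yl]oxy}hex-5-enoate
Conditions: 30 (3 equiv, in portions), TfOH (10 mol%), 4 Å MS, CH2Cl2/cyclohexane 1:2, 0 °C → rt
Reagents that add atoms: none
Why: Acid-catalysed trichloroacetimidate O-alkylation etherifies the tertiary β-hydroxy ketone without base, so retro-aldol and β-elimination are avoided; the two CH2 termini of the 2-substituted allyl unit are equivalent, so SN2 and SN2' attack give the same ether, and the C–O bond at the stereocentre is never broken.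

**Step 16**
Reactants: 31 2-(trimethylsilyl)ethyl (2S)-2-{2-[2,5-bis(tert-butyldimethylsilyloxy)phenyl]-2-oxoethyl}-2-{[(5E)-7-({(2E)-3-[4-(tert-butyldimethylsilyloxy)phenyl]prop-2-enoyl}oxy)-6-methyl-2-methylidenehept-5-en-1-yl]oxy}hex-5-enoate
Product: 32 2-(trimethylsilyl)ethyl (2S)-2-{2-[2,5-bis(tert-butyldimethylsilyloxy)phenyl]-2-oxoethyl}-6-[(3E)-5-({(2E)-3-[4-(tert-butyldimethylsilyloxy)phenyl]prop-2-enoyl}oxy)-4-methylpent-3-en-1-yl]-2,3,4,7-tetrahydrooxepine-2-carboxylate
Conditions: second-generation Grubbs catalyst RuCl2(=CHPh)(H2IMes)(PCy3) (2 × 5 mol%), CH2Cl2 (2 mM), 40 °C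
Reagents that add atoms: none
Why: Ring-closing metathesis starts at the monosubstituted butenyl alkene and closes onto the 1,1-disubstituted allyl ether, helped by the quaternary centre, to give the seven-membered ring with its trisubstituted olefin; the side-chain trisubstituted alkene and the cinnamate double bond are too hindered or electron-poor to compete.

**Step 17**
Reactants: 32 2-(trimethylsilyl)ethyl (2S)-2-{2-[2,5-bis(tert-butyldimethylsilyloxy)phenyl]-2-oxoethyl}-6-[(3E)-5-({(2E)-3-[4-(tert-butyldimethylsilyloxy)phenyl]prop-2-enoyl}oxy)-4-methylpent-3-en-1-yl]-2,3,4,7-tetrahydrooxepine-2-carboxylate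
Product: 34 (2S)-2-[2-(2,5-dihydroxyphenyl)-2-oxoethyl]-6-[(3E)-5-{[(2E)-3-(4-hydroxyphenyl)prop-2-enoyl]oxy}-4-methylpent-3-en-1-yl]-2,3,4,7-tetrahydrooxepine-2-carboxylic acid, via triphenol silylethyl ester 33 (not isolated)
Conditions: Bu4NF (6 equiv, 1 M in THF), THF, degassed, Ar, 0 °C → rt; then 0.5 M HCl to pH 3
Reagents that add atoms: none
Why: Fluoride-induced desilylation frees the three phenols within minutes, and the slower attack at the silylethyl silicon then fragments the ester (β-elimination to ethene), so the hindered acid is released without hydrolytic conditions that would endanger the coumarate ester or the β-alkoxy ketone.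

## Compound list

1 | 1-(2,5-dihydroxyphenyl)ethan-1-one (2',5'-dihydroxyacetophenone) | CC(=O)c1cc(O)ccc1O | starting material
2 | 1-[2,5-bis(tert-butyldimethylsilyloxy)phenyl]ethan-1-one | CC(=O)c1cc(O[Si](C)(C)C(C)(C)C)ccc1O[Si](C)(C)C(C)(C)C | intermediate
3 | {1-[2,5-bis(tert-butyldimethylsilyloxy)phenyl]ethenyloxy}trimethylsilane | C=C(O[Si](C)(C)C)c1cc(O[Si](C)(C)C(C)(C)C)ccc1O[Si](C)(C)C(C)(C)C | intermediate
4 | oxalyl chloride | O=C(Cl)C(=O)Cl | starting material
5 | 2-(trimethylsilyl)ethyl chlorooxoacetate | C[Si](C)(C)CCOC(=O)C(=O)Cl | intermediate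
6 | bis[2-(trimethylsilyl)ethyl] oxalate | C[Si](C)(C)CCOC(=O)C(=O)OCC[Si](C)(C)C | intermediate
7 | but-3-enylmagnesium bromide | C=CCC[Mg]Br | starting material
8 | bromomagnesium alkoxide of the hemiketal from 6 and 7 | C=CCCC(O[Mg]Br)(OCC[Si](C)(C)C)C(=O)OCC[Si](C)(C)C | intermediate
9 | 2-(trimethylsilyl)ethyl 2-oxohex-5-enoate | C=CCCC(=O)C(=O)OCC[Si](C)(C)C | intermediate
10 | 2-(trimethylsilyl)ethyl (2S)-2-{2-[2,5-bis(tert-butyldimethylsilyloxy)phenyl]-2-oxoethyl}-2-(trimethylsilyloxy)hex-5-enoate | C=CCC[C@](O[Si](C)(C)C)(CC(=O)c1cc(O[Si](C)(C)C(C)(C)C)ccc1O[Si](C)(C)C(C)(C)C)C(=O)OCC[Si](C)(C)C | intermediate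
11 | 2-(trimethylsilyl)ethyl (2S)-2-{2-[2,5-bis(tert-butyldimethylsilyloxy)phenyl]-2-oxoethyl}-2-hydroxyhex-5-enoate | C=CCC[C@](O)(CC(=O)c1cc(O[Si](C)(C)C(C)(C)C)ccc1O[Si](C)(C)C(C)(C)C)C(=O)OCC[Si](C)(C)C | intermediate
12 | 2-methylidenepropane-1,3-diol | C=C(CO)CO | starting material
13 | sodium 2-(hydroxymethyl)prop-2-en-1-olate | C=C(CO)C[O-].[Na+] | intermediate
14 | 2-{[(4-methoxyphenyl)methoxy]methyl}prop-2-en-1-ol | C=C(CO)COCc1ccc(OC)cc1 | intermediate
15 | triethyl orthoacetate (1,1,1-triethoxyethane) | CCOC(C)(OCC)OCC | starting material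
16 | 1-({[2-(1,1-diethoxyethoxymethyl)prop-2-en-1-yl]oxy}methyl)-4-methoxybenzene (mixed orthoester) | CCOC(C)(OCC)OCC(=C)COCc1ccc(OC)cc1 | intermediate
17 | 1-({[2-(1-ethoxyethenyloxymethyl)prop-2-en-1-yl]oxy}methyl)-4-methoxybenzene (ketene acetal) | C=C(OCC)OCC(=C)COCc1ccc(OC)cc1 | intermediate
18 | ethyl 4-{[(4-methoxyphenyl)methoxy]methyl}pent-4-enoate | CCOC(=O)CCC(=C)COCc1ccc(OC)cc1 | intermediate
19 | diisobutylaluminium salt of the ethyl hemiacetal of 20 | CCOC(CCC(=C)COCc1ccc(OC)cc1)O[Al](CC(C)C)CC(C)C | intermediate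
20 | 4-{[(4-methoxyphenyl)methoxy]methyl}pent-4-enal | O=CCCC(=C)COCc1ccc(OC)cc1 | intermediate
21 | ethyl 2-(triphenyl-λ5-phosphanylidene)propanoate | CCOC(=O)C(C)=P(c1ccccc1)(c1ccccc1)c1ccccc1 | starting material
22 | ethyl (2E)-6-{[(4-methoxyphenyl)methoxy]methyl}-2-methylhepta-2,6-dienoate | CCOC(=O)/C(C)=C/CCC(=C)COCc1ccc(OC)cc1 | intermediate
23 | diisobutylaluminium alkoxide of 24 | CC(C)C[Al](CC(C)C)OC/C(C)=C/CCC(=C)COCc1ccc(OC)cc1 | intermediate
24 | (2E)-6-{[(4-methoxyphenyl)methoxy]methyl}-2-methylhepta-2,6-dien-1-ol | OC/C(C)=C/CCC(=C)COCc1ccc(OC)cc1 | intermediate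
25 | (2E)-3-(4-hydroxyphenyl)prop-2-enoic acid (p-coumaric acid) | O=C(O)/C=C/c1ccc(O)cc1 | starting material
26 | tert-butyldimethylsilyl (2E)-3-[4-(tert-butyldimethylsilyloxy)phenyl]prop-2-enoate | CC(C)(C)[Si](C)(C)OC(=O)/C=C/c1ccc(O[Si](C)(C)C(C)(C)C)cc1 | intermediate
27 | (2E)-3-[4-(tert-butyldimethylsilyloxy)phenyl]prop-2-enoic acid | O=C(O)/C=C/c1ccc(O[Si](C)(C)C(C)(C)C)cc1 | intermediate
28 | (2E)-6-{[(4-methoxyphenyl)methoxy]methyl}-2-methylhepta-2,6-dien-1-yl (2E)-3-[4-(tert-butyldimethylsilyloxy)phenyl]prop-2-enoate | C=C(COCc1ccc(OC)cc1)CC/C=C(\C)COC(=O)/C=C/c1ccc(O[Si](C)(C)C(C)(C)C)cc1 | intermediate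
29 | (2E)-6-(hydroxymethyl)-2-methylhepta-2,6-dien-1-yl (2E)-3-[4-(tert-butyldimethylsilyloxy)phenyl]prop-2-enoate | C=C(CO)CC/C=C(\C)COC(=O)/C=C/c1ccc(O[Si](C)(C)C(C)(C)C)cc1 | intermediate
30 | (2E)-2-methyl-6-{[(2,2,2-trichloroethanimidoyl)oxy]methyl}hepta-2,6-dien-1-yl (2E)-3-[4-(tert-butyldimethylsilyloxy)phenyl]prop-2-enoate | C=C(COC(=N)C(Cl)(Cl)Cl)CC/C=C(\C)COC(=O)/C=C/c1ccc(O[Si](C)(C)C(C)(C)C)cc1 | intermediate
31 | 2-(trimethylsilyl)ethyl (2S)-2-{2-[2,5-bis(tert-butyldimethylsilyloxy)phenyl]-2-oxoethyl}-2-{[(5E)-7-({(2E)-3-[4-(tert-butyldimethylsilyloxy)phenyl]prop-2-enoyl}oxy)-6-methyl-2-methylidenehept-5-en-1-yl]oxy}hex-5-enoate | C=CCC[C@](OCC(=C)CC/C=C(\C)COC(=O)/C=C/c1ccc(O[Si](C)(C)C(C)(C)C)cc1)(CC(=O)c1cc(O[Si](C)(C)C(C)(C)C)ccc1O[Si](C)(C)C(C)(C)C)C(=O)OCC[Si](C)(C)C | intermediate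
32 | 2-(trimethylsilyl)ethyl (2S)-2-{2-[2,5-bis(tert-butyldimethylsilyloxy)phenyl]-2-oxoethyl}-6-[(3E)-5-({(2E)-3-[4-(tert-butyldimethylsilyloxy)phenyl]prop-2-enoyl}oxy)-4-methylpent-3-en-1-yl]-2,3,4,7-tetrahydrooxepine-2-carboxylate | C/C(=C\CCC1=CCC[C@](CC(=O)c2cc(O[Si](C)(C)C(C)(C)C)ccc2O[Si](C)(C)C(C)(C)C)(C(=O)OCC[Si](C)(C)C)OC1)COC(=O)/C=C/c1ccc(O[Si](C)(C)C(C)(C)C)cc1 | intermediate
33 | 2-(trimethylsilyl)ethyl (2S)-2-[2-(2,5-dihydroxyphenyl)-2-oxoethyl]-6-[(3E)-5-{[(2E)-3-(4-hydroxyphenyl)prop-2-enoyl]oxy}-4-methylpent-3-en-1-yl]-2,3,4,7-tetrahydrooxepine-2-carboxylate | C/C(=C\CCC1=CCC[C@](CC(=O)c2cc(O)ccc2O)(C(=O)OCC[Si](C)(C)C)OC1)COC(=O)/C=C/c1ccc(O)cc1 | intermediate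
34 | (2S)-2-[2-(2,5-dihydroxyphenyl)-2-oxoethyl]-6-[(3E)-5-{[(2E)-3-(4-hydroxyphenyl)prop-2-enoyl]oxy}-4-methylpent-3-en-1-yl]-2,3,4,7-tetrahydrooxepine-2-carboxylic acid (CNP0602535.2) | C/C(=C\CCC1=CCC[C@](CC(=O)c2cc(O)ccc2O)(C(=O)O)OC1)COC(=O)/C=C/c1ccc(O)cc1 | target

## Step count and risk

Total steps: 17.
Longest linear sequence: 11 steps (6, 7, 8, 9, 10, 12, 13, 14, 15, 16, 17), from 12 to 34.

Steps most likely to fail:

**Step 15 (etherification of the hindered tertiary carbinol).** The alcohol is a poor nucleophile, and the imidate may instead rearrange or cyclise onto its own trisubstituted alkene. The fallback sets out from 29 and 11 and comes back at 31. Alcohol 29 is acetylated (Ac2O, pyridine, DMAP cat., CH2Cl2, 0 °C) to (2E)-6-(acetoxymethyl)-2-methylhepta-2,6-dien-1-yl (2E)-3-[4-(tert-butyldimethylsilyloxy)phenyl]prop-2-enoate F4. Carbinol 11 is converted with Et2Zn (1.0 equiv, THF, 0 °C) into its ethylzinc alkoxide F5. The two are joined by allylic etherification with Pd(OAc)2 (5 mol%) and 2-(di-tert-butylphosphino)biphenyl (7.5 mol%) in THF at rt. Zerovalent palladium formed in situ ionises the unhindered 2-substituted allyl acetate much faster than the trisubstituted allylic coumarate, the resulting π-allyl has two equivalent termini, and the non-basic zinc alkoxide captures it without retro-aldol, giving 31.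

**Step 5 (asymmetric aldol).** The ortho-silyloxy aryl enolsilane and the homoallyl keto ester are both outside the tested scope of the catalyst, so conversion or ee may be poor. The fallback sets out from 3 and 9 and comes back at 11. The same Mukaiyama addition is run with ligand-free Cu(OTf)2 (10 mol%, CH2Cl2, −78 → 0 °C) to give the racemic tertiary trimethylsilyl ether F1 and, after 1 M HCl, the racemic hydroxy ketone F2. The enantiomers of F2 are separated by preparative supercritical-fluid chromatography on an amylose tris(3,5-dimethylphenylcarbamate) phase. The (S)-enantiomer is 11 and rejoins the route at step 15; the (R)-enantiomer F3 is set aside.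

**Step 17 (one-pot fluoride unmasking).** Basic Bu4NF could trigger β-elimination of the ring oxygen from the aryl ketone (followed by chromanone closure), attack the coumarate ester, or let the hydroquinone dianion oxidise in air. The fallback sets out from 32 and comes back at 34. KHF2 (3 equiv, MeOH/THF, rt) cleaves only the three phenolic silyl ethers and gives 33 as an isolated, purified compound. The silylethyl ester of 33 is then removed with anhydrous tris(dimethylamino)sulfonium difluorotrimethylsilicate (3 equiv, DMF, 0 °C) and quenched into pH 4 buffer to give 34. This fallback makes no compound outside the list (F0).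

## Further compounds

F1 | step 5 | racemic 2-(trimethylsilyl)ethyl 2-{2-[2,5-bis(tert-butyldimethylsilyloxy)phenyl]-2-oxoethyl}-2-(trimethylsilyloxy)hex-5-enoate | C=CCCC(O[Si](C)(C)C)(CC(=O)c1cc(O[Si](C)(C)C(C)(C)C)ccc1O[Si](C)(C)C(C)(C)C)C(=O)OCC[Si](C)(C)C
F2 | step 5 | racemic 2-(trimethylsilyl)ethyl 2-{2-[2,5-bis(tert-butyldimethylsilyloxy)phenyl]-2-oxoethyl}-2-hydroxyhex-5-enoate | C=CCCC(O)(CC(=O)c1cc(O[Si](C)(C)C(C)(C)C)ccc1O[Si](C)(C)C(C)(C)C)C(=O)OCC[Si](C)(C)C
F3 | step 5 | 2-(trimethylsilyl)ethyl (2R)-2-{2-[2,5-bis(tert-butyldimethylsilyloxy)phenyl]-2-oxoethyl}-2-hydroxyhex-5-enoate | C=CCC[C@@](O)(CC(=O)c1cc(O[Si](C)(C)C(C)(C)C)ccc1O[Si](C)(C)C(C)(C)C)C(=O)OCC[Si](C)(C)C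
F4 | step 15 | (2E)-6-(acetoxymethyl)-2-methylhepta-2,6-dien-1-yl (2E)-3-[4-(tert-butyldimethylsilyloxy)phenyl]prop-2-enoate | C=C(COC(C)=O)CC/C=C(\C)COC(=O)/C=C/c1ccc(O[Si](C)(C)C(C)(C)C)cc1
F5 | step 15 | ethylzinc alkoxide of 11, 2-(trimethylsilyl)ethyl (2S)-2-{2-[2,5-bis(tert-butyldimethylsilyloxy)phenyl]-2-oxoethyl}-2-[(ethylzincio)oxy]hex-5-enoate | C=CCC[C@](O[Zn]CC)(CC(=O)c1cc(O[Si](C)(C)C(C)(C)C)ccc1O[Si](C)(C)C(C)(C)C)C(=O)OCC[Si](C)(C)C
F0 | step 17 | none | none
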